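**Strategy.** The route rests on cutting ring A at C9–C10 and at C8–Br. C8 and C9 are the two carbons of a vinyl group on the gem-dimethyl carbon C7, and C10 is the α-carbon of a β-keto ester whose ketone is C11. One enantioselective bromine-atom-transfer radical cyclisation therefore closes ring A 6-endo and leaves the neopentylic bromine on C8. The precursor is an α-bromo-β-keto ester, racemic only at C10, that carries on the future spiro carbon C6 a symmetric ketal-protected ring B and a 2-methylbut-3-en-2-yl group. C6 and the ring B bromohydrin are set afterwards by desymmetrising enolisation and anti bromohydration.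

Key step: step 5

Assumption: skeleton atoms are numbered ring B C1–C5 (C2 = CHBr, C3 = C(OH)Me), spiro C6, ring A C7 (CMe2), C8 (CHBr), C9, C10, C11 (C–Me), so the target is (2S,3S,6S,8R) and compounds 16–20 are named with these locants; the first run settles the choice of ligand enantiomer in step 5; the amide antipode of step 9 is written as expected by analogy and is fixed by the first run, the mirror-image reagent being used if the sense is reversed.

Step 1
Reactants: 1 1,4-dioxaspiro[4.5]decane-8-carboxylic acid; 2 3-methylbut-2-en-1-ol (prenol)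
Product: 3 3-methylbut-2-en-1-yl 1,4-dioxaspiro[4.5]decane-8-carboxylate
Conditions: DCC, DMAP (cat.), CH2Cl2, 0 °C → rt
Reagents that add atoms: none
Why: Steglich esterification of an unhindered acid with a primary allylic alcohol runs through the O-acylisourea and the acylpyridinium ion without any acid, so the dioxolane is untouched and no stereocentre is involved.

Step 2
Reactants: 3 3-methylbut-2-en-1-yl 1,4-dioxaspiro[4.5]decane-8-carboxylate
Product: 6 8-(2-methylbut-3-en-2-yl)-1,4-dioxaspiro[4.5]decane-8-carboxylic acid, via silyl ketene acetal 4 (not isolated), via trimethylsilyl ester 5 (not isolated)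
Conditions: LiN(i-Pr)2, THF, −78 °C; Me3SiCl, −78 → 65 °C; aq. citric acid
Reagents that add atoms: none
Why: Ireland–Claisen rearrangement, in which the ester is enolised at its only α-hydrogen, silylated on oxygen and the ketene acetal undergoes the [3,3]-sigmatropic shift that joins the ring carbon to the dimethyl-substituted allyl terminus, a standard way to build two adjacent quaternary carbons; the new quaternary carbon bears two identical ring arms and is not a stereocentre.

Step 3
Reactants: 6 8-(2-methylbut-3-en-2-yl)-1,4-dioxaspiro[4.5]decane-8-carboxylic acid; 7 tert-butyl acetate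
Product: 10 tert-butyl 3-[8-(2-methylbut-3-en-2-yl)-1,4-dioxaspiro[4.5]decan-8-yl]-3-oxopropanoate, via acid chloride 8 (not isolated), via lithium enolate 9 (not isolated)
Conditions: 1-chloro-N,N,2-trimethylprop-1-en-1-amine, CH2Cl2, 0 °C → rt; then LiCH2CO2t-Bu (3 equiv, from 7 and LiN(i-Pr)2), THF, −78 → 0 °C; aq. NH4Cl
Reagents that add atoms: none
Why: Crossed Claisen condensation in which the doubly neopentylic acid is activated as its chloride under neutral conditions (no HCl, ketal safe) and acylates the small lithium enolate of tert-butyl acetate, whose excess deprotonates the β-keto ester as it forms and so prevents a second addition.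

Step 4
Reactants: 10 tert-butyl 3-[8-(2-methylbut-3-en-2-yl)-1,4-dioxaspiro[4.5]decan-8-yl]-3-oxopropanoate
Product: 11 tert-butyl 2-bromo-3-[8-(2-methylbut-3-en-2-yl)-1,4-dioxaspiro[4.5]decan-8-yl]-3-oxopropanoate (racemic at the C–Br carbon)
Conditions: NBS (1 equiv), Mg(ClO4)2 (0.3 equiv), EtOAc, −20 → 0 °C
Reagents that add atoms: N-bromosuccinimide, BrN1C(=O)CCC1=O
Why: Lewis-acid-catalysed α-bromination of a 1,3-dicarbonyl compound, in which Mg(ClO4)2 chelates and enolises the β-keto ester so that one equivalent of NBS brominates only the doubly activated carbon C10 while the isolated vinyl group is inert; the new centre is racemic, which does not matter because it becomes a planar radical in step 5.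

Step 5
Reactants: 11 tert-butyl 2-bromo-3-[8-(2-methylbut-3-en-2-yl)-1,4-dioxaspiro[4.5]decan-8-yl]-3-oxopropanoate
Product: 12 tert-butyl (10S,12R)-12-bromo-13,13-dimethyl-9-oxo-1,4-dioxadispiro[4.2.5.2]pentadecane-10-carboxylate
Conditions: Mg(ClO4)2 (1.1 equiv), 2,2'-(propane-2,2-diyl)bis(4-phenyl-4,5-dihydro-1,3-oxazole) (Ph-box, 1.2 equiv, enantiomer chosen to deliver the required C10 configuration), 4 Å molecular sieves, PhMe, −78 °C; BEt3 (substoichiometric, in portions), air
Reagents that add atoms: none
Why: Autoxidation of BEt3 supplies ethyl radicals that remove bromine from the magnesium-bound substrate, the electrophilic C10 radical adds to the terminal vinyl carbon C9, and the ring radical at C8 is quenched by bromine transfer from a second molecule of 11, which regenerates the C10 radical and keeps the chain going. The closest known reaction is the enantioselective bromine-atom-transfer cyclisation of unsaturated α-bromo-β-keto esters catalysed by Mg(ClO4)2 and a bis(oxazoline) and initiated by BEt3 and O2. Ring A closes in the 6-endo-trig mode, the usual preference of α-keto radicals whose carbonyl group ends up in the ring, reinforced here because 5-exo attack would have to occur at C8 next to the quaternary C7. The stereocentre at C10 (position 10 of 12) should be set by the chiral magnesium chelate, whose phenyl groups shield one face of the planar dicarbonyl radical. The stereocentre at C8 (position 12) should be set by substrate control in the bromine transfer, since the chair-like ring radical holds the chelated ester equatorial and should take bromine from the equatorial direction, away from the axial ring B methylene on C6, which places bromine cis to the ester. The step needs 6-endo regioselectivity, which the ring geometry supplies, and one absolute configuration at C8, which is relayed from C10 because the spiro carbon C6 is not yet stereogenic while ring B is symmetric.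

Step 6
Reactants: 12 tert-butyl (10S,12R)-12-bromo-13,13-dimethyl-9-oxo-1,4-dioxadispiro[4.2.5.2]pentadecane-10-carboxylate
Product: 14 (12R)-12-bromo-13,13-dimethyl-1,4-dioxadispiro[4.2.5.2]pentadecan-9-one, via β-keto acid 13 (not isolated)
Conditions: TsOH (anhydrous, 0.1 equiv), PhMe, 80 °C
Reagents that add atoms: none
Why: Acid-catalysed dealkoxycarbonylation, in which the tert-butyl ester loses isobutene and the β-keto acid decarboxylates through its cyclic transition state to the enol and then the ketone, so that no enolate is formed that could displace the 1,3-related C8 bromide, the anhydrous medium leaves the dioxolane intact and the C8 centre is not touched.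

Step 7
Reactants: 14 (12R)-12-bromo-13,13-dimethyl-1,4-dioxadispiro[4.2.5.2]pentadecan-9-one
Product: 15 (12R)-12-bromo-13,13-dimethyl-1,4-dioxadispiro[4.2.5.2]pentadec-9-en-9-yl trifluoromethanesulfonate
Conditions: Tf2O, 2,6-di-tert-butyl-4-methylpyridine, CH2Cl2, 0 °C → rt
Reagents that add atoms: trifluoromethanesulfonic anhydride, O=S(=O)(OS(=O)(=O)C(F)(F)F)C(F)(F)F
Why: Enol triflate formation under non-basic conditions, in which the carbonyl oxygen is sulfonylated and the only α-hydrogens, those on C10, are lost to the hindered pyridine, so the C10=C11 triflate forms regiospecifically without an enolate that could cyclise onto C8.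

Step 8
Reactants: 15 (12R)-12-bromo-13,13-dimethyl-1,4-dioxadispiro[4.2.5.2]pentadec-9-en-9-yl trifluoromethanesulfonate
Product: 16 (8R)-8-bromo-7,7-dimethyl-3-oxospiro[5.5]undec-10-en-11-yl trifluoromethanesulfonate
Conditions: 2 M HCl, THF, rt
Reagents that add atoms: water, O
Why: Acid-catalysed ketal hydrolysis frees the ring B ketone, while the vinyl triflate and the secondary bromide are inert to dilute aqueous acid at room temperature.

Step 9
Reactants: 16 (8R)-8-bromo-7,7-dimethyl-3-oxospiro[5.5]undec-10-en-11-yl trifluoromethanesulfonate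
Product: 18 (6R,8R)-8-bromo-7,7-dimethylspiro[5.5]undeca-2,10-diene-3,11-diyl bis(trifluoromethanesulfonate), via lithium enolate 17 (not isolated)
Conditions: (R,R)-HN[CH(Me)Ph]2·HCl, n-BuLi (2 equiv), THF, −78 °C (gives LiN[CH(Me)Ph]2·LiCl); add 16, −78 °C; then Comins' reagent, −78 → −20 °C
Reagents that add atoms: N-(5-chloropyridin-2-yl)-1,1,1-trifluoro-N-(trifluoromethanesulfonyl)methanesulfonamide (Comins' reagent), Clc1ccc(nc1)N(S(=O)(=O)C(F)(F)F)S(=O)(=O)C(F)(F)F
Why: Desymmetrising deprotonation with a homochiral lithium amide followed by O-sulfonylation of the enolate, in which ring B should sit in a chair with the bulky C7 equatorial and C11 axial, the amide removes the axial α-hydrogen on C2 in preference to that on C4, and this choice of arm makes the spiro carbon C6 stereogenic with the configuration shown, the (R,R) amide being chosen by analogy with its known sense on 4-tert-butylcyclohexanone with C7 in the place of the tert-butyl group.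

Step 10
Reactants: 18 (6R,8R)-8-bromo-7,7-dimethylspiro[5.5]undeca-2,10-diene-3,11-diyl bis(trifluoromethanesulfonate)
Product: 19 (6S,8R)-8-bromo-3,7,7,11-tetramethylspiro[5.5]undeca-2,10-diene
Conditions: Me2Zn (4 equiv), Pd(PPh3)4 (10 mol %), THF, 0 → 55 °C
Reagents that add atoms: dimethylzinc, C[Zn]C
Why: Twofold Negishi cross-coupling, in which zerovalent palladium inserts into each C(sp2)–OTf bond, methyl is transferred from zinc and reductive elimination gives both methyl-substituted ring alkenes without moving the double bonds, while the unactivated secondary alkyl bromide does not add oxidatively to a triphenylphosphine catalyst and C6 and C8 are untouched.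

Step 11
Reactants: 19 (6S,8R)-8-bromo-3,7,7,11-tetramethylspiro[5.5]undeca-2,10-diene
Product: 20 (2S,3S,6S,8R)-2,8-dibromo-3,7,7,11-tetramethylspiro[5.5]undec-10-en-3-ol (CNP0288382.1)
Conditions: NBS (1.05 equiv), THF/H2O, 0 °C, dark
Reagents that add atoms: N-bromosuccinimide, BrN1C(=O)CCC1=O; water, O
Why: Bromohydrin formation by electrophilic anti addition, in which NBS should choose the accessible ring B alkene over the ring A alkene (flanked by the spiro carbon and deactivated by the homoallylic bromine), the bromonium ion should form on the ring B face turned away from the axial C11 and its methyl group, and water opens it at the tertiary carbon C3 from the opposite face (Markovnikov), so that Br on C2 is cis to C7 and OH on C3 is cis to C11 as in the target.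

**Compound list**

1 | 1,4-dioxaspiro[4.5]decane-8-carboxylic acid | OC(=O)C1CCC2(CC1)OCCO2 | starting material
2 | 3-methylbut-2-en-1-ol (prenol) | CC(C)=CCO | starting material
3 | 3-methylbut-2-en-1-yl 1,4-dioxaspiro[4.5]decane-8-carboxylate | CC(C)=CCOC(=O)C1CCC2(CC1)OCCO2 | intermediate
4 | trimethyl({[(3-methylbut-2-en-1-yl)oxy](1,4-dioxaspiro[4.5]decan-8-ylidene)methyl}oxy)silane (silyl ketene acetal) | CC(C)=CCOC(O[Si](C)(C)C)=C1CCC2(CC1)OCCO2 | intermediate
5 | trimethylsilyl 8-(2-methylbut-3-en-2-yl)-1,4-dioxaspiro[4.5]decane-8-carboxylate | C=CC(C)(C)C1(CCC2(CC1)OCCO2)C(=O)O[Si](C)(C)C | intermediate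
6 | 8-(2-methylbut-3-en-2-yl)-1,4-dioxaspiro[4.5]decane-8-carboxylic acid | C=CC(C)(C)C1(CCC2(CC1)OCCO2)C(O)=O | intermediate
7 | tert-butyl acetate | CC(=O)OC(C)(C)C | starting material
8 | 8-(2-methylbut-3-en-2-yl)-1,4-dioxaspiro[4.5]decane-8-carbonyl chloride | C=CC(C)(C)C1(CCC2(CC1)OCCO2)C(Cl)=O | intermediate
9 | lithium 1-tert-butoxyethenolate (lithium enolate of tert-butyl acetate) | C=C(O[Li])OC(C)(C)C | intermediate
10 | tert-butyl 3-[8-(2-methylbut-3-en-2-yl)-1,4-dioxaspiro[4.5]decan-8-yl]-3-oxopropanoate | CC(C)(C)OC(=O)CC(=O)C1(CCC2(CC1)OCCO2)C(C)(C)C=C | intermediate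
11 | tert-butyl 2-bromo-3-[8-(2-methylbut-3-en-2-yl)-1,4-dioxaspiro[4.5]decan-8-yl]-3-oxopropanoate (racemic at C–Br) | CC(C)(C)OC(=O)C(Br)C(=O)C1(CCC2(CC1)OCCO2)C(C)(C)C=C | intermediate
12 | tert-butyl (10S,12R)-12-bromo-13,13-dimethyl-9-oxo-1,4-dioxadispiro[4.2.5.2]pentadecane-10-carboxylate | CC(C)(C)OC(=O)[C@H]1C[C@@H](Br)C(C)(C)C2(CCC3(CC2)OCCO3)C1=O | intermediate
13 | (10S,12R)-12-bromo-13,13-dimethyl-9-oxo-1,4-dioxadispiro[4.2.5.2]pentadecane-10-carboxylic acid | OC(=O)[C@H]1C[C@@H](Br)C(C)(C)C2(CCC3(CC2)OCCO3)C1=O | intermediate
14 | (12R)-12-bromo-13,13-dimethyl-1,4-dioxadispiro[4.2.5.2]pentadecan-9-one | O=C1CC[C@@H](Br)C(C)(C)C12CCC3(CC2)OCCO3 | intermediate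
15 | (12R)-12-bromo-13,13-dimethyl-1,4-dioxadispiro[4.2.5.2]pentadec-9-en-9-yl trifluoromethanesulfonate | FC(F)(F)S(=O)(=O)OC1=CC[C@@H](Br)C(C)(C)C12CCC3(CC2)OCCO3 | intermediate
16 | (8R)-8-bromo-7,7-dimethyl-3-oxospiro[5.5]undec-10-en-11-yl trifluoromethanesulfonate | FC(F)(F)S(=O)(=O)OC1=CC[C@@H](Br)C(C)(C)C12CCC(=O)CC2 | intermediate
17 | lithium (6R,8R)-8-bromo-7,7-dimethyl-11-(trifluoromethanesulfonyloxy)spiro[5.5]undeca-2,10-dien-3-olate | FC(F)(F)S(=O)(=O)OC1=CC[C@@H](Br)C(C)(C)[C@]12CCC(O[Li])=CC2 | intermediate
18 | (6R,8R)-8-bromo-7,7-dimethylspiro[5.5]undeca-2,10-diene-3,11-diyl bis(trifluoromethanesulfonate) | FC(F)(F)S(=O)(=O)OC1=CC[C@@H](Br)C(C)(C)[C@]12CCC(OS(=O)(=O)C(F)(F)F)=CC2 | intermediate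
19 | (6S,8R)-8-bromo-3,7,7,11-tetramethylspiro[5.5]undeca-2,10-diene | CC1=CC[C@@H](Br)C(C)(C)[C@]12CCC(C)=CC2 | intermediate
20 | (2S,3S,6S,8R)-2,8-dibromo-3,7,7,11-tetramethylspiro[5.5]undec-10-en-3-ol | CC1=CC[C@@H](Br)C(C)(C)[C@]12CC[C@](C)(O)[C@@H](Br)C2 | target

Total step count: 11. Longest linear sequence: 11 steps (1 → 20).

**Steps most likely to fail**

1. Step 5. The chiral chelate may shield the two faces of the C10 radical too unequally, or bromine may be delivered to both faces of the C8 ring radical; either leaves C8 in low enantiomeric purity. The fallback resolves C8 through a covalent chiral ketal; it sets out from 14 and comes back at 16. Ketone 14 of insufficient enantiomeric purity (or made with Mg(ClO4)2 alone) is heated with (R,R)-hydrobenzoin and catalytic TsOH in toluene while ethylene glycol is removed as its azeotrope. The ketal exchange should give (2R,3R,12R)-12-bromo-13,13-dimethyl-2,3-diphenyl-1,4-dioxadispiro[4.2.5.2]pentadecan-9-one F1 together with its (12S) epimer F2. Because the new ketal is twofold symmetric, C6 stays non-stereogenic, so F1 and F2 are diastereomers and are separated by crystallisation or chromatography. F1 is converted with Tf2O and 2,6-di-tert-butyl-4-methylpyridine into the enol triflate F3, and 3 M HCl in THF at 50 °C removes the ketal to give 16.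

2. Step 9. The amide may not discriminate well between the two ring B arms, because the ring B chair is not biased enough or because the remote C8 centre is mismatched, so both C6 epimers form. The fallback replaces reagent control by an enzymatic enol-ester resolution with recycling, a known way to desymmetrise 4,4-disubstituted cyclohexanones; it sets out from 16 and comes back at 18. Unselective enolisation (LiN(i-Pr)2, THF, −78 °C, then Ac2O) gives (6R,8R)-3-acetoxy-8-bromo-7,7-dimethylspiro[5.5]undeca-2,10-dien-11-yl trifluoromethanesulfonate F4 and its (6S) epimer F5. A Pseudomonas lipase with n-BuOH in diisopropyl ether, chosen by screening so that it spares F4, cleaves F5 back to 16, which is recycled. F4 is then cleaved with MeLi (2 equiv, THF, −78 °C) to the lithium enolate 17, which is trapped with Comins' reagent as in step 9 to give 18.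

3. Step 11. The bromonium ion may form on the ring B face syn to C11 (or NBS may attack the ring A alkene), which leads to the other trans-bromohydrin. The fallback uses the same face preference in the opposite sense by placing oxygen, not bromine, on the accessible face and bringing bromide in by SN2; it sets out from 19 and comes back at 20. OsO4 (cat.) with N-methylmorpholine N-oxide in acetone/H2O should dihydroxylate only the less hindered ring B alkene to (2R,3S,6S,8R)-8-bromo-3,7,7,11-tetramethylspiro[5.5]undec-10-ene-2,3-diol F6. 1,1'-Sulfonyldiimidazole and NaH in THF close the cyclic sulfate F7 without an oxidant that could touch the ring A alkene. LiBr in THF opens it at the secondary carbon C2 with inversion to lithium (2S,3S,6S,8R)-2,8-dibromo-3,7,7,11-tetramethylspiro[5.5]undec-10-en-3-yl sulfate F8, and catalytic H2SO4 in wet THF hydrolyses the sulfate ester to 20.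

Further compounds
F1 | step 5 | (2R,3R,12R)-12-bromo-13,13-dimethyl-2,3-diphenyl-1,4-dioxadispiro[4.2.5.2]pentadecan-9-one | O=C1CC[C@@H](Br)C(C)(C)C12CCC3(CC2)O[C@H](c4ccccc4)[C@@H](c5ccccc5)O3
F2 | step 5 | (2R,3R,12S)-12-bromo-13,13-dimethyl-2,3-diphenyl-1,4-dioxadispiro[4.2.5.2]pentadecan-9-one | O=C1CC[C@H](Br)C(C)(C)C12CCC3(CC2)O[C@H](c4ccccc4)[C@@H](c5ccccc5)O3
F3 | step 5 | (2R,3R,12R)-12-bromo-13,13-dimethyl-2,3-diphenyl-1,4-dioxadispiro[4.2.5.2]pentadec-9-en-9-yl trifluoromethanesulfonate | FC(F)(F)S(=O)(=O)OC1=CC[C@@H](Br)C(C)(C)C12CCC3(CC2)O[C@H](c4ccccc4)[C@@H](c5ccccc5)O3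
F4 | step 9 | (6R,8R)-3-acetoxy-8-bromo-7,7-dimethylspiro[5.5]undeca-2,10-dien-11-yl trifluoromethanesulfonate | FC(F)(F)S(=O)(=O)OC1=CC[C@@H](Br)C(C)(C)[C@]12CCC(OC(C)=O)=CC2
F5 | step 9 | (6S,8R)-3-acetoxy-8-bromo-7,7-dimethylspiro[5.5]undeca-2,10-dien-11-yl trifluoromethanesulfonate | FC(F)(F)S(=O)(=O)OC1=CC[C@@H](Br)C(C)(C)[C@@]12CCC(OC(C)=O)=CC2
F6 | step 11 | (2R,3S,6S,8R)-8-bromo-3,7,7,11-tetramethylspiro[5.5]undec-10-ene-2,3-diol | CC1=CC[C@@H](Br)C(C)(C)[C@]12CC[C@](C)(O)[C@H](O)C2
F7 | step 11 | (2R,3S,6S,8R)-8-bromo-3,7,7,11-tetramethylspiro[5.5]undec-10-ene-2,3-diyl sulfate (cyclic sulfate) | CC1=CC[C@@H](Br)C(C)(C)[C@]12CC[C@]3(C)OS(=O)(=O)O[C@@H]3C2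
F8 | step 11 | lithium (2S,3S,6S,8R)-2,8-dibromo-3,7,7,11-tetramethylspiro[5.5]undec-10-en-3-yl sulfate | CC1=CC[C@@H](Br)C(C)(C)[C@]12CC[C@](C)(OS(=O)(=O)[O-])[C@@H](Br)C2.[Li+]
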